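**Retrosynthetic overview**

1. The route rests on one feature of the target: the oxolane C3–C4 bond joins the β-carbons (C8' and C8) of two identical 4-hydroxy-3,5-dimethoxyphenyl-C3 units, the ring CH2–O–CH2 carbons are their γ-carbons, and the two benzylic α-carbons differ only in that the one on the C4 arm carries OH.
2. Oxolane O–CH2 bond: 5-exo-tet Williamson closure of a primary alcohol onto a CH2I group; the diol comes from hydride reduction of a γ-aryl-γ-lactone and the CH2I from the carboxyl group of a paraconic acid.
3. Paraconic acid: hydrogenolysis of one benzylic C–O bond of a C2-symmetric cis-fused bislactone (either bond gives the same product); the enantiomers are separated at this acid.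
4. Bislactone: oxidative β–β dimerisation of two molecules of sinapic acid, which makes the C8–C8' bond and both lactone C–O bonds in one operation.
5. Ring order: both γ-lactone rings (step 1), one lactone opened (step 2), the second lactone reduced and the oxolane closed last (steps 8 and 9).

Key step: step 1

**Remarks on the chemistry**

- Compounds 3, 4 and 5 are racemates; their names and SMILES show the enantiomer that is carried forward.
- In step 3 whichever enantiomer of 1-phenylethylamine gives the salt of the (2S,3S,4R) acid as the less soluble diastereomer is taken.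
- Locants: C7, C8, C9 are the benzylic, β and γ carbons of the carbinol-bearing unit; C7', C8', C9' are those of the benzyl-bearing unit.

**Route**

Step 1
Reactants: 1 sinapic acid (two molecules)
Product: 4 racemic bislactone (1S,4S,5S,8S)-4,8-bis(4-hydroxy-3,5-dimethoxyphenyl)-3,7-dioxabicyclo[3.3.0]octane-2,6-dione (cis-fused; both aryl groups exo), via sinapic acid phenoxyl radical 2 (not isolated), via bis(quinone methide) diacid 3 (not isolated)
Conditions: FeCl3·6H2O (1.1 equiv per phenol, added slowly), acetone–H2O, N2, rt; precipitate filtered off
Reagents that add atoms: none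
Why: FeCl3 takes one electron and one proton from each phenol to give radical 2, whose spin is shared by O-4, C-1 and the β-carbon, and two radicals join β to β to give bis(quinone methide) 3, of which only the like (C2) pairing can go on to a bicycle. The closest known reaction type is the biomimetic oxidative dehydrodimerisation of hydroxycinnamic acids to dilactones. Each lactone ring closes by 5-exo-trig oxa-conjugate addition of the carboxylate of one half to the quinone methide carbon of the other half, which restores the aromatic ring. The two bridgehead centres come out cis because a bicyclo[3.3.0]octane of this size can only be cis-fused, and each benzylic centre is set by closure with its aryl group on the open convex face, trans to the neighbouring bridgehead substituent. The step needs β–β coupling in preference to β–5 and β–O–4 coupling; the methoxy groups at C-3 and C-5 occupy the ring positions ortho to the phenol and crowd O-4, and the tethered carboxylates capture the quinone methides before water can. Nothing chiral is present, so the product should form as the racemate.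

Step 2
Reactants: 4 racemic bislactone
Product: 5 racemic paraconic acid (2S,3S,4R)-4-(4-hydroxy-3,5-dimethoxybenzyl)-2-(4-hydroxy-3,5-dimethoxyphenyl)-5-oxooxolane-3-carboxylic acid
Conditions: H2 (1 atm), 10% Pd/C, THF–AcOH, rt; stopped after one equivalent of H2
Reagents that add atoms: none
Why: Heterogeneous hydrogenolysis of a benzylic acyloxy C–O bond; the two such bonds are related by the C2 axis so the first cleavage gives one product, it relieves the strain of the bicycle and leaves an unstrained γ-lactone that should react more slowly, and the three remaining stereocentres are not touched.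

Step 3
Reactants: 5 racemic paraconic acid; 6 1-phenylethylamine (the enantiomer that crystallises with the required acid)
Product: 7 1-phenylethylammonium (2S,3S,4R)-4-(4-hydroxy-3,5-dimethoxybenzyl)-2-(4-hydroxy-3,5-dimethoxyphenyl)-5-oxooxolane-3-carboxylate (crystalline salt)
Conditions: 6 (1.0 equiv), EtOH, reflux then slow cooling; recrystallisation from EtOH–H2O until the liberated acid is enantiopure by chiral HPLC
Reagents that add atoms: 1-phenylethylamine, CC(N)c1ccccc1
Why: Classical resolution, in which the carboxylic acid (far more acidic than the phenols) forms two diastereomeric ammonium carboxylates of different solubility, so the absolute configuration of all three centres is fixed here by separation.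

Step 4
Reactants: 7 crystalline salt
Product: 8 (2S,3S,4R)-4-(4-hydroxy-3,5-dimethoxybenzyl)-2-(4-hydroxy-3,5-dimethoxyphenyl)-5-oxooxolane-3-carboxylic acid (single enantiomer)
Conditions: 1 M aq HCl, EtOAc, 0 °C
Reagents that add atoms: none
Why: Acid–base liberation, in which the carboxylate is protonated by mineral acid and the free acid passes into ethyl acetate while the lactone is stable to cold dilute acid.

Step 5
Reactants: 8 resolved paraconic acid
Product: 9 (3R,4R,5S)-3-(4-hydroxy-3,5-dimethoxybenzyl)-4-(hydroxymethyl)-5-(4-hydroxy-3,5-dimethoxyphenyl)oxolan-2-one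
Conditions: BH3·THF (excess), THF, 0 °C to rt; MeOH quench, evaporation; used at once
Reagents that add atoms: none
Why: Chemoselective borane reduction of a carboxylic acid through its acyloxyborane beside a γ-lactone, as is usual for paraconic acids; the phenols only form aryl borates that methanol cleaves again, and no stereocentre is involved (the label at C-4 changes only because CO2H becomes CH2OH).

Step 6
Reactants: 9 hydroxymethyl lactone
Product: 10 (3R,4S,5S)-3-(4-hydroxy-3,5-dimethoxybenzyl)-5-(4-hydroxy-3,5-dimethoxyphenyl)-4-(iodomethyl)oxolan-2-one
Conditions: PPh3, I2, imidazole, THF–MeCN, 0 °C to rt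
Reagents that add atoms: iodine, II
Why: Appel-type iodination, in which the primary alcohol becomes an alkoxyphosphonium salt that iodide displaces by SN2 at the CH2 group; phenols cannot be displaced this way, and imidazole is too weak a base to enolise the lactone.

Step 7
Reactants: 10 iodomethyl lactone
Product: 11 (3R,4S,5S)-3-[4-(tert-butyldimethylsilyloxy)-3,5-dimethoxybenzyl]-5-[4-(tert-butyldimethylsilyloxy)-3,5-dimethoxyphenyl]-4-(iodomethyl)oxolan-2-one
Conditions: TBSCl, imidazole, DMF, rt
Reagents that add atoms: tert-butyldimethylsilyl chloride, CC(C)(C)[Si](C)(C)Cl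
Why: Standard silylation of phenols, placed here because a free para-phenoxide under the basic hydride conditions of step 8 could expel the benzylic lactone oxygen as a quinone methide that hydride would reduce, which would erase the carbinol oxygen.

Step 8
Reactants: 11 bis-silylated iodomethyl lactone
Product: 12 (1S,2S,3R)-3-[4-(tert-butyldimethylsilyloxy)-3,5-dimethoxybenzyl]-1-[4-(tert-butyldimethylsilyloxy)-3,5-dimethoxyphenyl]-2-(iodomethyl)butane-1,4-diol
Conditions: LiBH4, THF, 0 °C to rt; aq NH4Cl, extraction; crude product used at once
Reagents that add atoms: none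
Why: Lithium borohydride reduction of a lactone to the 1,4-diol by two hydride additions at the carbonyl carbon; the benzylic C–O bond is not broken so the carbinol centre keeps its configuration, aryl silyl ethers are tolerated, and a β-branched primary iodide should be attacked by borohydride only slowly at this temperature.

Step 9
Reactants: 12 silylated iodo diol
Product: 13 (S)-[4-(tert-butyldimethylsilyloxy)-3,5-dimethoxyphenyl]{(3R,4R)-4-[4-(tert-butyldimethylsilyloxy)-3,5-dimethoxybenzyl]oxolan-3-yl}methanol
Conditions: NaH (1.2 equiv), THF, 0 °C to rt
Reagents that add atoms: none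
Why: Intramolecular Williamson ether synthesis, in which the primary alkoxide closes the oxolane by 5-exo-tet displacement of iodide while the benzylic alkoxide could only form an oxetane by the much slower 4-exo-tet path, so the ether oxygen ends up between the two γ-carbons and no stereocentre takes part.

Step 10
Reactants: 13 bis-silylated oxolane
Product: 14 target, (S)-(4-hydroxy-3,5-dimethoxyphenyl)[(3R,4R)-4-(4-hydroxy-3,5-dimethoxybenzyl)oxolan-3-yl]methanol
Conditions: Bu4NF, AcOH, THF, 0 °C
Reagents that add atoms: none
Why: Fluoride cleavage of aryl silyl ethers driven by the Si–F bond, with acetic acid buffering the phenoxide so that the para-hydroxybenzylic alcohol is not exposed to base and the aliphatic C–O bonds stay intact.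

**Compound list**

1 | sinapic acid, (E)-3-(4-hydroxy-3,5-dimethoxyphenyl)prop-2-enoic acid | COc1cc(/C=C/C(=O)O)cc(OC)c1O | starting material
2 | sinapic acid phenoxyl radical | COc1cc(/C=C/C(=O)O)cc(OC)c1[O] | intermediate
3 | bis(quinone methide) diacid, racemic (2R,3R)-2,3-bis[(3,5-dimethoxy-4-oxocyclohexa-2,5-dien-1-ylidene)methyl]butanedioic acid | OC(=O)[C@H](C=C1C=C(OC)C(=O)C(OC)=C1)[C@@H](C=C1C=C(OC)C(=O)C(OC)=C1)C(=O)O | intermediate
4 | racemic bislactone, (1S,4S,5S,8S)-4,8-bis(4-hydroxy-3,5-dimethoxyphenyl)-3,7-dioxabicyclo[3.3.0]octane-2,6-dione | COc1cc(cc(OC)c1O)[C@H]1OC(=O)[C@H]2[C@@H]1C(=O)O[C@@H]2c1cc(OC)c(O)c(OC)c1 | intermediate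
5 | racemic paraconic acid, (2S,3S,4R)-4-(4-hydroxy-3,5-dimethoxybenzyl)-2-(4-hydroxy-3,5-dimethoxyphenyl)-5-oxooxolane-3-carboxylic acid | COc1cc(cc(OC)c1O)[C@H]1OC(=O)[C@H](Cc2cc(OC)c(O)c(OC)c2)[C@@H]1C(=O)O | intermediate
6 | 1-phenylethylamine, one enantiomer (drawn without its configuration throughout, including in salt 7) | CC(N)c1ccccc1 | starting material
7 | 1-phenylethylammonium salt of the (2S,3S,4R) acid | COc1cc(cc(OC)c1O)[C@H]1OC(=O)[C@H](Cc2cc(OC)c(O)c(OC)c2)[C@@H]1C(=O)[O-].CC([NH3+])c1ccccc1 | intermediate
8 | (2S,3S,4R)-4-(4-hydroxy-3,5-dimethoxybenzyl)-2-(4-hydroxy-3,5-dimethoxyphenyl)-5-oxooxolane-3-carboxylic acid, single enantiomer | COc1cc(cc(OC)c1O)[C@H]1OC(=O)[C@H](Cc2cc(OC)c(O)c(OC)c2)[C@@H]1C(=O)O | intermediate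
9 | (3R,4R,5S)-3-(4-hydroxy-3,5-dimethoxybenzyl)-4-(hydroxymethyl)-5-(4-hydroxy-3,5-dimethoxyphenyl)oxolan-2-one | COc1cc(cc(OC)c1O)[C@H]1OC(=O)[C@H](Cc2cc(OC)c(O)c(OC)c2)[C@@H]1CO | intermediate
10 | (3R,4S,5S)-3-(4-hydroxy-3,5-dimethoxybenzyl)-5-(4-hydroxy-3,5-dimethoxyphenyl)-4-(iodomethyl)oxolan-2-one | COc1cc(cc(OC)c1O)[C@H]1OC(=O)[C@H](Cc2cc(OC)c(O)c(OC)c2)[C@@H]1CI | intermediate
11 | bis(tert-butyldimethylsilyl) ether of 10 | COc1cc(cc(OC)c1O[Si](C)(C)C(C)(C)C)[C@H]1OC(=O)[C@H](Cc2cc(OC)c(O[Si](C)(C)C(C)(C)C)c(OC)c2)[C@@H]1CI | intermediate
12 | (1S,2S,3R)-3-[4-(tert-butyldimethylsilyloxy)-3,5-dimethoxybenzyl]-1-[4-(tert-butyldimethylsilyloxy)-3,5-dimethoxyphenyl]-2-(iodomethyl)butane-1,4-diol | COc1cc(cc(OC)c1O[Si](C)(C)C(C)(C)C)[C@@H](O)[C@@H](CI)[C@@H](Cc1cc(OC)c(O[Si](C)(C)C(C)(C)C)c(OC)c1)CO | intermediate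
13 | bis(tert-butyldimethylsilyl) ether of the target | COc1cc(cc(OC)c1O[Si](C)(C)C(C)(C)C)[C@@H](O)[C@H]1COC[C@@H]1Cc1cc(OC)c(O[Si](C)(C)C(C)(C)C)c(OC)c1 | intermediate
14 | (S)-(4-hydroxy-3,5-dimethoxyphenyl)[(3R,4R)-4-(4-hydroxy-3,5-dimethoxybenzyl)oxolan-3-yl]methanol | COc1cc(C[C@H]2COC[C@@H]2[C@H](O)c2cc(OC)c(O)c(OC)c2)cc(OC)c1O | target

**Step count**

Total: 10 steps. Longest linear sequence: 10 steps, from sinapic acid 1 to 14; the resolving amine 6 enters at step 3.

**Steps most likely to fail**

Step 3. The two diastereomeric salts may co-crystallise or fail to crystallise, so that the enantiomers are not separated cleanly. Fallback: the separation is moved to a neutral compound and done by chromatography. It sets out from racemic acid 5, which is reduced with BH3·THF exactly as in step 5 to the racemic hydroxymethyl lactone F1. F1 is then separated into its enantiomers by preparative supercritical-fluid chromatography on an amylose tris(3,5-dimethylphenylcarbamate) phase, and the (3R,4R,5S) enantiomer rejoins the route at 9.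

Step 2. The hydrogenolysis may not stop after the first benzylic C–O bond, so that the second lactone is cleaved as well and the carbinol oxygen is lost. Fallback: ionic hydrogenation in place of catalytic hydrogenolysis. It sets out from 4, which is treated with Et3SiH in CF3CO2H–CH2Cl2 at 0 °C. Strain-assisted heterolysis of one protonated lactone gives a para-hydroxybenzylic cation that takes hydride from the silane, and the route is rejoined at 5. In the monolactone the same ionisation is answered by fast re-closure of the five-membered ring. Friedel–Crafts capture of the cation is ruled out by geometry, because the remaining aryl group and the new benzyl group lie on opposite faces of the lactone. This fallback makes no compound outside the list (F0).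

Step 8. Borohydride may displace the primary iodide (hydrodeiodination) in competition with reduction of the lactone, or basic alkoxyborates may epimerise the lactone α-carbon before it is reduced. Fallback: the reduction is handed to an electrophilic hydride. It sets out from 11, which is treated with iBu2AlH (excess) in CH2Cl2 at −78 °C, warming to −20 °C. This reagent is delivered through coordination to the carbonyl oxygen, has no SN2 reactivity towards alkyl iodides and is not basic enough to enolise the lactone. After Rochelle-salt work-up the route is rejoined at 12. This fallback makes no compound outside the list (F0).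

**Further compounds**

F1 | step 3 | racemic (3R,4R,5S)-3-(4-hydroxy-3,5-dimethoxybenzyl)-4-(hydroxymethyl)-5-(4-hydroxy-3,5-dimethoxyphenyl)oxolan-2-one (enantiomer carried forward shown) | COc1cc(cc(OC)c1O)[C@H]1OC(=O)[C@H](Cc2cc(OC)c(O)c(OC)c2)[C@@H]1CO
F0 | step 2 | none | none
F0 | step 8 | none | none
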